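**Plan**

1. Cuts: (a) the O–benzyl bond of a protected ring A phenol (last step); (b) ring B, the seven-membered lactone, at the ester C(=O)–O bond and at the diaryl ether O–C bond on ring A, giving a 2-fluoro-3-formylbenzoyl chloride (ring A) and 6,7-dihydroxy-2,2,5-trimethylchroman-4-one (rings C and D); (c) ring D at the C4–C4a bond and at one C–H bond of a C2 methyl group.
2. Feature used: in ring D the quaternary C2 (O1, two CH3) lies β to the aryl ketone C4, so C4, C3, C2 and one C2 methyl carbon can be the four ring carbons of a 3-aryloxy-3-methylcyclobutanone hung on O1, with boron on the ortho carbon C4a; ring D is therefore grown from this four-membered ring and not closed directly as a six-membered ring.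
3. Forward: ring C is functionalised first (Dakin oxidation, catechol acetonide, bromination), the cyclobutanone is built on O1 by ketene [2+2] cycloaddition to the aryl isopropenyl ether, ring D arises by rhodium-catalysed transannular arylation and strain-driven β-carbon elimination (four- to six-membered ring), and ring B is closed last by one-pot acylation/SNAr with the separately made ring A fragment.
4. Stereochemistry: the target has no stereocentre; the only stereocentre of the route (a racemic dichlorocyclobutanone) disappears on dechlorination.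

Key step: step 9

Remark: ring A is the formyl-bearing benzene ring, ring B the seven-membered lactone, ring C the central benzene ring and ring D the pyranone, numbered as in chroman-4-one (O1, C2, C3, C4, C4a, C8a); 2,4-dihydroxy-6-methylbenzaldehyde and 2,6-difluoro-4-methylbenzaldehyde are assumed to be commercially available.

**Route**

Step 1
Reactants: 1 2,4-dihydroxy-6-methylbenzaldehyde
Product: 2 6-methylbenzene-1,2,4-triol
Conditions: H2O2 (30% aq., 1.1 equiv), NaOH (aq.), 0 °C → rt, N2; then HCl (aq.); crude product used at once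
Reagents that add atoms: hydrogen peroxide, OO
Why: Dakin oxidation, in which the hydroperoxide adduct of the aldehyde undergoes aryl migration assisted by the ortho and para phenoxides and the aryl formate is hydrolysed in the same pot.

Step 2
Reactants: 2 6-methylbenzene-1,2,4-triol
Product: 3 2,2,7-trimethyl-1,3-benzodioxol-5-ol
Conditions: 2,2-dimethoxypropane, TsOH·H2O (cat.), toluene, reflux with removal of MeOH (4 Å sieves), N2
Reagents that add atoms: 2,2-dimethoxypropane, COC(C)(C)OC
Why: Acid-catalysed transketalisation, in which only the vicinal hydroxyl pair can close the five-membered dioxole, so the isolated hydroxyl (the future O1) stays free.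

Step 3
Reactants: 3 2,2,7-trimethyl-1,3-benzodioxol-5-ol
Product: 4 6-bromo-2,2,7-trimethyl-1,3-benzodioxol-5-ol
Conditions: NBS (1.0 equiv), MeCN, −20 °C → 0 °C
Reagents that add atoms: N-bromosuccinimide, O=C1CCC(=O)N1Br
Why: Electrophilic aromatic bromination ortho to the free phenol, which should go to the position para to a dioxole oxygen (the future C4a) and not to the position flanked by two oxygens, as is usual for 1,3-benzodioxol-5-ols.

Step 4
Reactants: 4 6-bromo-2,2,7-trimethyl-1,3-benzodioxol-5-ol
Product: 5 6-bromo-2,2,7-trimethyl-1,3-benzodioxol-5-yl acetate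
Conditions: Ac2O, pyridine (solvent), rt
Reagents that add atoms: acetic anhydride, CC(=O)OC(C)=O
Why: Routine O-acetylation of a phenol, which provides the ester carbonyl for methylenation.

Step 5
Reactants: 5 6-bromo-2,2,7-trimethyl-1,3-benzodioxol-5-yl acetate
Product: 6 5-bromo-2,2,4-trimethyl-6-(prop-1-en-2-yloxy)-1,3-benzodioxole
Conditions: Cp2TiMe2 (2.5 equiv), toluene/THF, 65 °C, dark; chromatography on Et3N-deactivated silica
Reagents that add atoms: dimethyltitanocene, C[Ti](C)(C1C=CC=C1)C1C=CC=C1
Why: Petasis methylenation, in which titanocene methylidene converts the ester C=O into the enol ether through an oxatitanacyclobutane while the aryl bromide and the ketal stay inert.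

Step 6
Reactants: 6 5-bromo-2,2,4-trimethyl-6-(prop-1-en-2-yloxy)-1,3-benzodioxole
Product: 7 racemic 3-[(6-bromo-2,2,7-trimethyl-1,3-benzodioxol-5-yl)oxy]-2,2-dichloro-3-methylcyclobutan-1-one
Conditions: Cl3CCOCl, Zn dust (activated), POCl3, Et2O, 0 °C → rt
Reagents that add atoms: trichloroacetyl chloride (source of dichloroketene), ClC(Cl)(Cl)C(Cl)=O
Why: Ketene–alkene [2+2] cycloaddition, in which the ketene carbonyl carbon bonds to the CH2 terminus of the electron-rich enol ether so that the ether carbon becomes C3 of the cyclobutanone; the new stereocentre forms as the racemate and is erased in step 7.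

Step 7
Reactants: 7 racemic 3-[(6-bromo-2,2,7-trimethyl-1,3-benzodioxol-5-yl)oxy]-2,2-dichloro-3-methylcyclobutan-1-one
Product: 8 3-[(6-bromo-2,2,7-trimethyl-1,3-benzodioxol-5-yl)oxy]-3-methylcyclobutan-1-one
Conditions: Zn dust, AcOH, 0 °C → rt
Reagents that add atoms: none
Why: Reductive dechlorination of an α,α-dichloroketone through zinc enolates that the solvent protonates at once, the standard route to 3-alkoxycyclobutanones.

Step 8
Reactants: 8 3-[(6-bromo-2,2,7-trimethyl-1,3-benzodioxol-5-yl)oxy]-3-methylcyclobutan-1-one
Product: 9 3-methyl-3-{[2,2,7-trimethyl-6-(4,4,5,5-tetramethyl-1,3,2-dioxaborolan-2-yl)-1,3-benzodioxol-5-yl]oxy}cyclobutan-1-one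
Conditions: B2pin2, Pd2(dba)3 (2 mol %), XPhos (8 mol %), KOAc, 1,4-dioxane, 90 °C
Reagents that add atoms: bis(pinacolato)diboron, CC1(C)OB(OC1(C)C)B1OC(C)(C)C(C)(C)O1
Why: Miyaura borylation, in which the bulky electron-rich phosphine allows oxidative addition of the doubly ortho-substituted bromide to zerovalent palladium and KOAc is too weak a base to enolise the ketone.

Step 9
Reactants: 9 3-methyl-3-{[2,2,7-trimethyl-6-(4,4,5,5-tetramethyl-1,3,2-dioxaborolan-2-yl)-1,3-benzodioxol-5-yl]oxy}cyclobutan-1-one
Product: 13 2,2,6,6,9-pentamethyl-6,7-dihydro-8H-[1,3]dioxolo[4,5-g]chromen-8-one (acetonide of 6,7-dihydroxy-2,2,5-trimethylchroman-4-one), via arylrhodium 10 (not isolated), via rhodium methanochromanolate 11 (not isolated), via alkylrhodium 12 (not isolated)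
Conditions: [Rh(OH)(cod)]2 (5 mol %), 1,4-dioxane/H2O (10:1), 70 °C
Reagents that add atoms: none
Why: Proposed new method: transmetalation of the pinacol boronate to the monovalent rhodium hydroxide gives arylrhodium 10, which adds across the four-membered ring to the strained ketone (6-exo-trig closure of ring D by C4a–C4 bond formation) to give the 2,4-methanochroman-4-olate 11; strain-driven β-carbon elimination then cleaves one of the two equivalent C4–CH2 bonds, and protonolysis of alkylrhodium 12 by water turns the expelled ring carbon into the second C2 methyl group and regenerates the rhodium hydroxide. The closest known reaction type is the rhodium-catalysed addition of arylboron reagents to cyclobutanones with ring opening by β-carbon elimination, together with the ring opening of tertiary cyclobutanols by the same elementary step; the oxygen tether and the six-membered ring closure are the untested elements. No stereocentre is formed, because C2 ends with two methyl groups and the two ring CH2 groups of 9 are mirror-related, so there is also no regiochemical choice in the C–C cleavage. The step needs intramolecular addition to outrun protodeboronation of the doubly ortho-substituted boronate, which the enforced proximity of the C–Rh bond to the carbonyl carbon across the ring and the base-free aqueous medium should secure. β-Hydride elimination from 12 is impossible because its β-carbon is quaternary, and the only other exit, β-aryloxy elimination, would give a 2-hydroxyaryl enone that should reclose by oxa-Michael addition to the same chromanone 13.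

Step 10
Reactants: 13 2,2,6,6,9-pentamethyl-6,7-dihydro-8H-[1,3]dioxolo[4,5-g]chromen-8-one
Product: 14 6,7-dihydroxy-2,2,5-trimethylchroman-4-one
Conditions: TFA/H2O (9:1), 40 °C, N2
Reagents that add atoms: none
Why: Acid hydrolysis of the catechol isopropylidene ketal, to which the chromanone (a ring type normally made in strong acid) should be stable.

Step 11
Reactants: 15 2,6-difluoro-4-methylbenzaldehyde
Product: 16 2-(benzyloxy)-6-fluoro-4-methylbenzaldehyde
Conditions: BnOH (1.0 equiv), NaH, THF, 0 °C → rt
Reagents that add atoms: benzyl alcohol, OCc1ccccc1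
Why: SNAr displacement of a fluoride ortho to the formyl group by benzyloxide via a Meisenheimer adduct, after which the new alkoxy group deactivates the ring and the second fluoride stays.

Step 12
Reactants: 16 2-(benzyloxy)-6-fluoro-4-methylbenzaldehyde
Product: 17 6-(benzyloxy)-3-bromo-2-fluoro-4-methylbenzaldehyde
Conditions: NBS, DMF, rt
Reagents that add atoms: N-bromosuccinimide, O=C1CCC(=O)N1Br
Why: Electrophilic aromatic bromination para to the benzyloxy group, the strongest director on the ring, which places bromine between F and CH3.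

Step 13
Reactants: 17 6-(benzyloxy)-3-bromo-2-fluoro-4-methylbenzaldehyde
Product: 18 4-(benzyloxy)-2-fluoro-3-formyl-6-methylbenzoic acid
Conditions: CO (1 atm), Pd(OAc)2 (5 mol %), Xantphos (5 mol %), Et3N, DMF/H2O (5:1), 80 °C; acidic work-up
Reagents that add atoms: carbon monoxide, [C-]#[O+]; water, O
Why: Palladium-catalysed hydroxycarbonylation (oxidative addition of the aryl bromide to zerovalent palladium, CO insertion, hydrolysis of the acylpalladium), which leaves the C–F bond and the aldehyde untouched.

Step 14
Reactants: 18 4-(benzyloxy)-2-fluoro-3-formyl-6-methylbenzoic acid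
Product: 19 4-(benzyloxy)-2-fluoro-3-formyl-6-methylbenzoyl chloride
Conditions: (COCl)2, DMF (cat.), CH2Cl2, 0 °C → rt; evaporate and use crude
Reagents that add atoms: oxalyl chloride, O=C(Cl)C(Cl)=O
Why: Acyl chloride formation through the chloroiminium (Vilsmeier-type) catalyst, the reliable way to activate a 2,6-disubstituted benzoic acid.

Step 15
Reactants: 14 6,7-dihydroxy-2,2,5-trimethylchroman-4-one; 19 4-(benzyloxy)-2-fluoro-3-formyl-6-methylbenzoyl chloride
Product: 22 O-benzylmollicellin B (mollicellin B with its ring A phenol as benzyl ether), via 7-O-aroyl ester 20 (not isolated), via 6-O-aroyl ester 21 (not isolated)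
Conditions: Cs2CO3 (2.5 equiv), MeCN (high dilution), slow addition of 19 at 0 °C, then 60 °C
Reagents that add atoms: none
Why: Acylation of the catechol monoanion followed by intramolecular SNAr closure of the seven-membered ring (fluoride activated by the ortho formyl and ortho aryl ester groups), in which fast O-to-O acyl migration places the acyl group on the less acidic, hindered 6-oxygen and leaves the phenoxide para to the C4 ketone to displace fluoride, which sets the orientation of ring B.

Step 16
Reactants: 22 O-benzylmollicellin B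
Product: 23 mollicellin B
Conditions: BCl3 (1 M in CH2Cl2, 3 equiv), pentamethylbenzene, CH2Cl2, −78 °C → −20 °C; MeOH/H2O quench
Reagents that add atoms: none
Why: Lewis acid cleavage of the benzyl aryl ether, assisted by chelation of boron between the ether oxygen and the ortho formyl oxygen, with pentamethylbenzene trapping the benzyl cation by Friedel–Crafts alkylation while lactone, chromanone and aldehyde should survive at low temperature.

**Compound list**

1 | 2,4-dihydroxy-6-methylbenzaldehyde | Cc1cc(O)cc(O)c1C=O | starting material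
2 | 6-methylbenzene-1,2,4-triol | Cc1cc(O)cc(O)c1O | intermediate
3 | 2,2,7-trimethyl-1,3-benzodioxol-5-ol | Cc1cc(O)cc2OC(C)(C)Oc12 | intermediate
4 | 6-bromo-2,2,7-trimethyl-1,3-benzodioxol-5-ol | Cc1c(Br)c(O)cc2OC(C)(C)Oc12 | intermediate
5 | 6-bromo-2,2,7-trimethyl-1,3-benzodioxol-5-yl acetate | CC(=O)Oc1cc2OC(C)(C)Oc2c(C)c1Br | intermediate
6 | 5-bromo-2,2,4-trimethyl-6-(prop-1-en-2-yloxy)-1,3-benzodioxole | C=C(C)Oc1cc2OC(C)(C)Oc2c(C)c1Br | intermediate
7 | racemic 3-[(6-bromo-2,2,7-trimethyl-1,3-benzodioxol-5-yl)oxy]-2,2-dichloro-3-methylcyclobutan-1-one | O=C1CC(C)(Oc2cc3OC(C)(C)Oc3c(C)c2Br)C1(Cl)Cl | intermediate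
8 | 3-[(6-bromo-2,2,7-trimethyl-1,3-benzodioxol-5-yl)oxy]-3-methylcyclobutan-1-one | O=C1CC(C)(Oc2cc3OC(C)(C)Oc3c(C)c2Br)C1 | intermediate
9 | 3-methyl-3-{[2,2,7-trimethyl-6-(4,4,5,5-tetramethyl-1,3,2-dioxaborolan-2-yl)-1,3-benzodioxol-5-yl]oxy}cyclobutan-1-one | O=C1CC(C)(Oc2cc3OC(C)(C)Oc3c(C)c2B2OC(C)(C)C(C)(C)O2)C1 | intermediate
10 | arylrhodium species formed from 9 by boron-to-rhodium exchange (not isolated; cod ligand not drawn) | O=C1CC(C)(Oc2cc3OC(C)(C)Oc3c(C)c2[Rh])C1 | intermediate
11 | rhodium 6,7-(isopropylidenedioxy)-2,5-dimethyl-2,4-methanochroman-4-olate (not isolated; cod ligand not drawn) | [Rh]OC12CC(C)(C1)Oc1cc3OC(C)(C)Oc3c(C)c12 | intermediate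
12 | alkylrhodium species, the C2-(rhodiomethyl) derivative of 13 (not isolated; cod ligand not drawn) | [Rh]CC1(C)CC(=O)c2c(C)c3OC(C)(C)Oc3cc2O1 | intermediate
13 | 2,2,6,6,9-pentamethyl-6,7-dihydro-8H-[1,3]dioxolo[4,5-g]chromen-8-one | CC1(C)CC(=O)c2c(C)c3OC(C)(C)Oc3cc2O1 | intermediate
14 | 6,7-dihydroxy-2,2,5-trimethylchroman-4-one | CC1(C)CC(=O)c2c(C)c(O)c(O)cc2O1 | intermediate
15 | 2,6-difluoro-4-methylbenzaldehyde | Cc1cc(F)c(C=O)c(F)c1 | starting material
16 | 2-(benzyloxy)-6-fluoro-4-methylbenzaldehyde | Cc1cc(F)c(C=O)c(OCc2ccccc2)c1 | intermediate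
17 | 6-(benzyloxy)-3-bromo-2-fluoro-4-methylbenzaldehyde | Cc1cc(OCc2ccccc2)c(C=O)c(F)c1Br | intermediate
18 | 4-(benzyloxy)-2-fluoro-3-formyl-6-methylbenzoic acid | Cc1cc(OCc2ccccc2)c(C=O)c(F)c1C(=O)O | intermediate
19 | 4-(benzyloxy)-2-fluoro-3-formyl-6-methylbenzoyl chloride | Cc1cc(OCc2ccccc2)c(C=O)c(F)c1C(Cl)=O | intermediate
20 | 6-hydroxy-2,2,5-trimethyl-4-oxochroman-7-yl 4-(benzyloxy)-2-fluoro-3-formyl-6-methylbenzoate (not isolated) | Cc1cc(OCc2ccccc2)c(C=O)c(F)c1C(=O)Oc1cc2OC(C)(C)CC(=O)c2c(C)c1O | intermediate
21 | 7-hydroxy-2,2,5-trimethyl-4-oxochroman-6-yl 4-(benzyloxy)-2-fluoro-3-formyl-6-methylbenzoate (not isolated) | Cc1cc(OCc2ccccc2)c(C=O)c(F)c1C(=O)Oc1c(C)c2C(=O)CC(C)(C)Oc2cc1O | intermediate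
22 | O-benzylmollicellin B (benzyl ether of the ring A phenol of mollicellin B) | Cc1cc(OCc3ccccc3)c(C=O)c2c1C(=O)Oc1c(cc3c(c1C)C(=O)CC(C)(C)O3)O2 | intermediate
23 | mollicellin B | Cc1cc(O)c(C=O)c2c1C(=O)Oc1c(cc3c(c1C)C(=O)CC(C)(C)O3)O2 | target

**Count and risks**

Total step count: 16. Longest linear sequence: 12 steps (steps 1–10, 15, 16); the ring A branch (steps 11–14) joins at step 15.

The three steps most likely to fail:

(1) Step 9. The hindered, electron-rich boronate may lose boron by protonolysis, or transfer its aryl group to rhodium too slowly, before the aryl group reaches the ketone. The fallback sets out from bromide 8 and comes back at 13. It forms the same C4a–C4 bond stoichiometrically: bromine–lithium exchange (t-BuLi, THF/Et2O, −100 °C; intramolecular Barbier or Parham-type cyclisation) should give the bridged tertiary cyclobutanol 6,7-(isopropylidenedioxy)-2,5-dimethyl-2,4-methanochroman-4-ol F1. The known ring opening of tertiary cyclobutanols by β-carbon elimination and protonolysis ([Rh(OH)(cod)]2 cat., toluene, 100 °C) should then give 13.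

(2) Step 15. After acyl migration the ring may close through the other phenoxide, giving the reversed orientation of ring B, or the ester may oligomerise instead of closing the seven-membered ring. The fallback sets out from 14 and 18 and comes back at 22. It separates the two catechol oxygens by protecting groups and forms the ether before the ester.
- Selective methoxymethylation of the more acidic 7-hydroxyl (MOMCl, K2CO3, acetone) should give 6-hydroxy-7-(methoxymethoxy)-2,2,5-trimethylchroman-4-one F2.
- Allylation (allyl bromide, K2CO3, DMF) should give 6-(allyloxy)-7-(methoxymethoxy)-2,2,5-trimethylchroman-4-one F3.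
- HCl/MeOH should free the 7-hydroxyl to give 6-(allyloxy)-7-hydroxy-2,2,5-trimethylchroman-4-one F4.
- Acid 18 is converted (allyl bromide, K2CO3, DMF) to allyl 4-(benzyloxy)-2-fluoro-3-formyl-6-methylbenzoate F5.
- Intermolecular SNAr of F4 on F5 (K2CO3, DMF, 80 °C) should give allyl 2-{[6-(allyloxy)-2,2,5-trimethyl-4-oxochroman-7-yl]oxy}-4-(benzyloxy)-3-formyl-6-methylbenzoate F6; with no free ortho hydroxyl, Smiles migration is excluded.
- Both allyl groups are removed with Pd(PPh3)4 (zerovalent palladium) and morpholine to give 4-(benzyloxy)-3-formyl-2-[(6-hydroxy-2,2,5-trimethyl-4-oxochroman-7-yl)oxy]-6-methylbenzoic acid F7.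
- Lactonisation of F7 (trifluoroacetic anhydride, toluene, rt) should give 22.

(3) Step 7. The zinc enolate formed during dechlorination may expel the β-aryloxide and fragment the four-membered ring. The fallback sets out from 6 and comes back at 8 without passing through 7. A keteniminium [2+2] cycloaddition (N,N-dimethylacetamide, Tf2O, 2,4,6-collidine, 1,2-dichloroethane, −15 °C → 80 °C) should give N-{3-[(6-bromo-2,2,7-trimethyl-1,3-benzodioxol-5-yl)oxy]-3-methylcyclobutylidene}-N-methylmethanaminium triflate F8. Hydrolysis with aqueous NaHCO3 should give 8, so no halogen has to be removed.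

**Further compounds**

F1 | step 9 | 6,7-(isopropylidenedioxy)-2,5-dimethyl-2,4-methanochroman-4-ol | OC12CC(C)(C1)Oc1cc3OC(C)(C)Oc3c(C)c12
F2 | step 15 | 6-hydroxy-7-(methoxymethoxy)-2,2,5-trimethylchroman-4-one | CC1(C)CC(=O)c2c(C)c(O)c(OCOC)cc2O1
F3 | step 15 | 6-(allyloxy)-7-(methoxymethoxy)-2,2,5-trimethylchroman-4-one | CC1(C)CC(=O)c2c(C)c(OCC=C)c(OCOC)cc2O1
F4 | step 15 | 6-(allyloxy)-7-hydroxy-2,2,5-trimethylchroman-4-one | CC1(C)CC(=O)c2c(C)c(OCC=C)c(O)cc2O1
F5 | step 15 | allyl 4-(benzyloxy)-2-fluoro-3-formyl-6-methylbenzoate | Cc1cc(OCc2ccccc2)c(C=O)c(F)c1C(=O)OCC=C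
F6 | step 15 | allyl 2-{[6-(allyloxy)-2,2,5-trimethyl-4-oxochroman-7-yl]oxy}-4-(benzyloxy)-3-formyl-6-methylbenzoate | Cc1cc(OCc2ccccc2)c(C=O)c(Oc2cc3OC(C)(C)CC(=O)c3c(C)c2OCC=C)c1C(=O)OCC=C
F7 | step 15 | 4-(benzyloxy)-3-formyl-2-[(6-hydroxy-2,2,5-trimethyl-4-oxochroman-7-yl)oxy]-6-methylbenzoic acid | Cc1cc(OCc2ccccc2)c(C=O)c(Oc2cc3OC(C)(C)CC(=O)c3c(C)c2O)c1C(=O)O
F8 | step 7 | N-{3-[(6-bromo-2,2,7-trimethyl-1,3-benzodioxol-5-yl)oxy]-3-methylcyclobutylidene}-N-methylmethanaminium triflate | C[N+](C)=C1CC(C)(Oc2cc3OC(C)(C)Oc3c(C)c2Br)C1.[O-]S(=O)(=O)C(F)(F)F
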